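The route rests on cutting the bicyclic core at C3–C4 and C5–C10. In ring A the fusion atoms C5 and C10 (quaternary, methyl-bearing) lie between oxygenated C1 and ester-bearing C4. A 2-silyloxy diene C3=C2–C1(OSi)=C10 and an ynoate C4≡C5, linked by the chain C6–C9, are therefore the matching partners. One thermal intramolecular Diels–Alder reaction closes rings A and B at once and sets quaternary C10 from the C9 stereocentre. Its precursor is an acyclic (Z)-silyl dienol ether whose C9 already carries the C8 methylidene and the silyl-protected C11–C12 arm, and whose chain ends in a methyl alk-2-ynoate. C4, C5 and C1 are set afterwards.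

Key step: step 12

Remark: atom labels C1–C20 are the labdane positions of the target (C1 acetoxy-bearing, C4 ester-bearing, C5/C10 ring fusion, C8 methylidene-bearing, C9 side-chain-bearing, C17 exocyclic CH2, C20 methyl on C10).

Assumption: the (4S,5S) bromodiazaborolidine of step 7 is taken to expose the Re face of C10 in ketene acetal 11, which gives (3S) in acid 12; should a trial show the opposite sense, the (4R,5R) reagent is used and nothing else changes.

Step 1
Reactants: 1 propane-1,3-diol
Product: 2 3-[(triisopropylsilyl)oxy]propan-1-ol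
Conditions: TIPSCl (1 equiv), imidazole, 1 (3 equiv), DMF, 0 °C → rt
Reagents that add atoms: chlorotriisopropylsilane, CC(C)[Si](Cl)(C(C)C)C(C)C
Why: O-silylation of a primary alcohol, held at the mono-ether by the threefold excess of the cheap symmetric diol; TIPS is chosen because this ether must later outlast cleavage of a TBS enol ether.

Step 2
Reactants: 2 3-[(triisopropylsilyl)oxy]propan-1-ol
Product: 3 3-[(triisopropylsilyl)oxy]propanal
Conditions: TEMPO (10 mol %), PhI(OAc)2, CH2Cl2, rt
Reagents that add atoms: none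
Why: TEMPO-mediated (oxoammonium) oxidation of a primary alcohol stops at the aldehyde under neutral conditions, which avoids β-elimination of the silyloxy group.

Step 3
Reactants: 4 triethyl phosphonoacetate, 5 4-bromobut-1-yne
Product: 6 ethyl 2-(diethoxyphosphoryl)hex-5-ynoate
Conditions: NaH, NaI (cat.), THF/DMF, 0 → 60 °C
Reagents that add atoms: none
Why: SN2 C-alkylation of the sodium salt of a malonate-type carbon acid by a primary bromide, with excess 5 and catalytic iodide offsetting competing elimination and the alkyne C–H too weakly acidic to interfere.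

Step 4
Reactants: 6 ethyl 2-(diethoxyphosphoryl)hex-5-ynoate, 3 3-[(triisopropylsilyl)oxy]propanal
Product: 7 ethyl (2E)-2-(but-3-yn-1-yl)-5-[(triisopropylsilyl)oxy]pent-2-enoate
Conditions: NaH, THF, 0 °C → rt
Reagents that add atoms: none
Why: Horner–Wadsworth–Emmons olefination of an unhindered aldehyde with an α-alkyl phosphonoacetate should favour the (E) trisubstituted ester (ester trans to the C11 chain), and the minor (Z) isomer is to be removed by chromatography so that a single alkene geometry enters the rearrangement.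

Step 5
Reactants: 7 ethyl (2E)-2-(but-3-yn-1-yl)-5-[(triisopropylsilyl)oxy]pent-2-enoate
Product: 8 (2E)-2-(but-3-yn-1-yl)-5-[(triisopropylsilyl)oxy]pent-2-en-1-ol
Conditions: DIBAL-H (i-Bu2AlH, 2.2 equiv), CH2Cl2, −78 → 0 °C; aq. potassium sodium tartrate
Reagents that add atoms: none
Why: 1,2-Reduction of an α,β-unsaturated ester to the allylic alcohol by a dialkylaluminium hydride, which at low temperature leaves the alkene geometry, the terminal alkyne and the silyl ether untouched.

Step 6
Reactants: 8 (2E)-2-(but-3-yn-1-yl)-5-[(triisopropylsilyl)oxy]pent-2-en-1-ol, 9 propanoyl chloride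
Product: 10 (2E)-2-(but-3-yn-1-yl)-5-[(triisopropylsilyl)oxy]pent-2-en-1-yl propanoate
Conditions: Et3N, DMAP (cat.), CH2Cl2, 0 °C
Reagents that add atoms: none
Why: DMAP-catalysed O-acylation of a primary allylic alcohol with an acid chloride.

Step 7
Reactants: 10 (2E)-2-(but-3-yn-1-yl)-5-[(triisopropylsilyl)oxy]pent-2-en-1-yl propanoate
Product: 12 (2S,3S)-2-methyl-4-methylidene-3-{2-[(triisopropylsilyl)oxy]ethyl}oct-7-ynoic acid, via boron ketene acetal 11 (not isolated)
Conditions: preformed (4S,5S)-2-bromo-1,3-bis{[3,5-bis(trifluoromethyl)phenyl]sulfonyl}-4,5-diphenyl-1,3,2-diazaborolidine (1.2 equiv), i-Pr2NEt, CH2Cl2, −78 °C, then −20 → 4 °C (several days); aqueous work-up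
Reagents that add atoms: none
Why: Enantioselective Ireland–Claisen rearrangement, in which soft enolisation by the C2-symmetric bromoborane and i-Pr2NEt should give ketene acetal 11 with methyl cis to O–B, whose chair [3,3] shift (C11 chain of the (E) alkene equatorial) forms C9–C10 and the C8=C17 methylidene while the sulfonamide ligand shields one enolate face and so sets C9 as S; the C10 configuration is of no consequence because step 10 erases it.

Step 8
Reactants: 12 (2S,3S)-2-methyl-4-methylidene-3-{2-[(triisopropylsilyl)oxy]ethyl}oct-7-ynoic acid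
Product: 13 (2S,3S)-N-methoxy-N,2-dimethyl-4-methylidene-3-{2-[(triisopropylsilyl)oxy]ethyl}oct-7-ynamide
Conditions: MeNHOMe·HCl, EDC·HCl, HOBt (cat.), N-methylmorpholine, CH2Cl2, 0 °C → rt
Reagents that add atoms: N,O-dimethylhydroxylamine hydrochloride, CNOC.Cl
Why: Carbodiimide-mediated amide coupling to the N-methoxy-N-methylamide, where any epimerisation at C10 is harmless because that centre becomes sp2 in step 10.

Step 9
Reactants: 13 (2S,3S)-N-methoxy-N,2-dimethyl-4-methylidene-3-{2-[(triisopropylsilyl)oxy]ethyl}oct-7-ynamide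
Product: 14 (4S,5S)-4-methyl-6-methylidene-5-{2-[(triisopropylsilyl)oxy]ethyl}dec-1-en-9-yn-3-one
Conditions: CH2=CHMgBr (3 equiv), THF, −20 → 0 °C; inverse quench into cold 1 M HCl
Reagents that add atoms: vinylmagnesium bromide, C=C[Mg]Br
Why: Weinreb ketone synthesis, in which the N-methoxy-N-methylamide takes up one vinyl group only, the excess reagent covers deprotonation of the alkyne, and the acidic inverse quench keeps the liberated hydroxylamine from adding to the enone.

Step 10
Reactants: 14 (4S,5S)-4-methyl-6-methylidene-5-{2-[(triisopropylsilyl)oxy]ethyl}dec-1-en-9-yn-3-one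
Product: 15 (3Z,5R)-3-[(tert-butyldimethylsilyl)oxy]-4-methyl-6-methylidene-5-{2-[(triisopropylsilyl)oxy]ethyl}deca-1,3-dien-9-yne
Conditions: TBSOTf, Et3N, CH2Cl2, −78 → 0 °C
Reagents that add atoms: tert-butyldimethylsilyl trifluoromethanesulfonate, CC(C)(C)[Si](C)(C)OS(=O)(=O)C(F)(F)F
Why: Soft enolisation of a vinyl ketone to the 2-silyloxy diene (O-silylation, then deprotonation at C10, the only enolisable position), in which the (Z) isomer should prevail because the branched C9 substituent prefers the site cis to the small O–Si oxygen and leaves methyl cis to the vinyl group; C9 is not touched.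

Step 11
Reactants: 15 (3Z,5R)-3-[(tert-butyldimethylsilyl)oxy]-4-methyl-6-methylidene-5-{2-[(triisopropylsilyl)oxy]ethyl}deca-1,3-dien-9-yne
Product: 17 methyl (7R,8Z)-9-[(tert-butyldimethylsilyl)oxy]-8-methyl-6-methylidene-7-{2-[(triisopropylsilyl)oxy]ethyl}undeca-8,10-dien-2-ynoate, via lithium acetylide 16 (not isolated)
Conditions: LDA (LiN(i-Pr)2, 1.05 equiv), THF, −78 °C; ClCO2Me, −78 → −20 °C
Reagents that add atoms: methyl chloroformate, COC(Cl)=O
Why: Deprotonation of the terminal alkyne by a non-nucleophilic amide base and C-acylation of acetylide 16 with a chloroformate, with the TBS enol ether and the TIPS ether inert to LDA at −78 °C, which is why the ynoate is installed only after the enone has been masked as the diene.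

Step 12
Reactants: 17 methyl (7R,8Z)-9-[(tert-butyldimethylsilyl)oxy]-8-methyl-6-methylidene-7-{2-[(triisopropylsilyl)oxy]ethyl}undeca-8,10-dien-2-ynoate
Product: 18 methyl (4aS,5R)-4-[(tert-butyldimethylsilyl)oxy]-4a-methyl-6-methylidene-5-{2-[(triisopropylsilyl)oxy]ethyl}-2,4a,5,6,7,8-hexahydronaphthalene-1-carboxylate
Conditions: PhMe (0.01 M), BHT (10 mol %), 150 °C, sealed base-washed tube
Reagents that add atoms: none
Why: Concerted, normal-electron-demand intramolecular [4+2] cycloaddition in which the nucleophilic enol ether terminus C10 bonds to the electrophilic β-carbon C5 of the ynoate and C3 bonds to C4, the tether enforcing the electronically favoured orientation. The closest known reactions are thermal intramolecular Diels–Alder reactions of 1,3,9-decatrienes that carry the future angular methyl on the diene terminus, and of tethered alk-2-ynoates that give cyclohexa-1,4-dienes. Ring A closes as the cycloadduct ring itself (C10, C1, C2, C3 from the diene, C4 and C5 from the alkyne), and ring B closes as a fused six-membered ring because the four-carbon tether C9–C8–C7–C6 joins C10 to C5. The one new stereocentre, quaternary C10, is controlled by C9 through allylic 1,3-strain: C9–H lies in the diene plane next to the cis C1–OTBS group, so the C8 branch delivers the ynoate to one diene face and the C11 arm ends up cis to the C10 methyl (4aS). Only this diene-face selectivity is needed, since an alkyne dienophile leaves no endo/exo or ring-fusion question and quaternary C10 prevents aromatisation; dilution, BHT and a temperature kept below that of the competing 1,5-hydrogen shift from the cis methyl should keep the reaction clean.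

Step 13
Reactants: 18 methyl (4aS,5R)-4-[(tert-butyldimethylsilyl)oxy]-4a-methyl-6-methylidene-5-{2-[(triisopropylsilyl)oxy]ethyl}-2,4a,5,6,7,8-hexahydronaphthalene-1-carboxylate
Product: 20 methyl (1R,4aS,5R,8aS)-4-[(tert-butyldimethylsilyl)oxy]-1,4a-dimethyl-6-methylidene-5-{2-[(triisopropylsilyl)oxy]ethyl}-1,2,4a,5,6,7,8,8a-octahydronaphthalene-1-carboxylate, via lithium ester enolate 19 (not isolated)
Conditions: Li (2.5 equiv), NH3(l)/THF, t-BuOH (1.0 equiv), −78 °C; isoprene; MeI, −78 → −33 °C
Reagents that add atoms: iodomethane, CI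
Why: Dissolving-metal (Birch-type) reductive alkylation of a tetrasubstituted α,β-unsaturated ester, in which C5 is protonated anti to the axial C10 methyl to give the trans ring fusion and enolate 19 is then methylated at C4 from the face opposite that methyl (equatorial entry), leaving the ester axial and cis to C20; the silyl enol ether, the isolated methylidene and the silyl ether are not reduced.

Step 14
Reactants: 20 methyl (1R,4aS,5R,8aS)-4-[(tert-butyldimethylsilyl)oxy]-1,4a-dimethyl-6-methylidene-5-{2-[(triisopropylsilyl)oxy]ethyl}-1,2,4a,5,6,7,8,8a-octahydronaphthalene-1-carboxylate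
Product: 21 methyl (1R,4aS,5R,8aS)-1,4a-dimethyl-6-methylidene-4-oxo-5-{2-[(triisopropylsilyl)oxy]ethyl}decahydronaphthalene-1-carboxylate
Conditions: TBAF (n-Bu4NF), AcOH, THF, 0 °C
Reagents that add atoms: none
Why: Fluoride-induced cleavage of a silyl enol ether, which is far faster than that of a primary TIPS ether, with acetic acid protonating C2; C10 is quaternary, so nothing can epimerise.

Step 15
Reactants: 21 methyl (1R,4aS,5R,8aS)-1,4a-dimethyl-6-methylidene-4-oxo-5-{2-[(triisopropylsilyl)oxy]ethyl}decahydronaphthalene-1-carboxylate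
Product: 22 methyl (1R,4S,4aS,5R,8aS)-4-hydroxy-1,4a-dimethyl-6-methylidene-5-{2-[(triisopropylsilyl)oxy]ethyl}decahydronaphthalene-1-carboxylate
Conditions: NaBH4, MeOH, 0 °C → rt
Reagents that add atoms: none
Why: Borohydride reduction of a cyclohexanone, in which hydride should enter axially on the face away from the axial C10 methyl (the equatorial trajectory is blocked by the C11 arm) to give the equatorial (1S) alcohol cis to C20, the hindered methyl ester staying intact.

Step 16
Reactants: 22 methyl (1R,4S,4aS,5R,8aS)-4-hydroxy-1,4a-dimethyl-6-methylidene-5-{2-[(triisopropylsilyl)oxy]ethyl}decahydronaphthalene-1-carboxylate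
Product: 23 methyl (1R,4S,4aS,5R,8aS)-4-(acetyloxy)-1,4a-dimethyl-6-methylidene-5-{2-[(triisopropylsilyl)oxy]ethyl}decahydronaphthalene-1-carboxylate
Conditions: Ac2O, pyridine, DMAP, 40 °C
Reagents that add atoms: acetic anhydride, CC(=O)OC(C)=O
Why: DMAP-catalysed acetylation of the secondary alcohol with retention at C1, done before the aldehyde is unveiled so that the C1 oxygen cannot add to C12.

Step 17
Reactants: 23 methyl (1R,4S,4aS,5R,8aS)-4-(acetyloxy)-1,4a-dimethyl-6-methylidene-5-{2-[(triisopropylsilyl)oxy]ethyl}decahydronaphthalene-1-carboxylate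
Product: 24 methyl (1R,4S,4aS,5R,8aS)-4-(acetyloxy)-5-(2-hydroxyethyl)-1,4a-dimethyl-6-methylidenedecahydronaphthalene-1-carboxylate
Conditions: HF·pyridine, pyridine, THF, 0 °C → rt
Reagents that add atoms: none
Why: Fluoride cleavage of the primary silyl ether under buffered, non-basic conditions that leave the acetate, the methyl ester and the exocyclic alkene alone.

Step 18
Reactants: 24 methyl (1R,4S,4aS,5R,8aS)-4-(acetyloxy)-5-(2-hydroxyethyl)-1,4a-dimethyl-6-methylidenedecahydronaphthalene-1-carboxylate
Product: 25 methyl (1R,4S,4aS,5R,8aS)-4-(acetyloxy)-1,4a-dimethyl-6-methylidene-5-(2-oxoethyl)decahydronaphthalene-1-carboxylate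
Conditions: TEMPO (10 mol %), PhI(OAc)2, CH2Cl2, rt
Reagents that add atoms: none
Why: TEMPO-mediated oxidation of the primary alcohol to the C12 aldehyde under neutral conditions that do not enolise it or affect the esters and the alkene.

Step 19
Reactants: 25 methyl (1R,4S,4aS,5R,8aS)-4-(acetyloxy)-1,4a-dimethyl-6-methylidene-5-(2-oxoethyl)decahydronaphthalene-1-carboxylate
Product: 26 methyl (1R,4S,4aS,5R,8aS)-4-(acetyloxy)-1,4a-dimethyl-6-methylidene-5-[(2E)-3-methyl-4-oxobut-2-en-1-yl]decahydronaphthalene-1-carboxylate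
Conditions: Ph3P=C(CH3)CHO, PhMe, 90 °C
Reagents that add atoms: 2-(triphenylphosphoranylidene)propanal, CC(C=O)=P(c1ccccc1)(c1ccccc1)c1ccccc1
Why: Wittig olefination with a stabilised formyl ylide, which should give the (E) trisubstituted enal (C12=C13) and does not react with the esters.

Step 20
Reactants: 26 methyl (1R,4S,4aS,5R,8aS)-4-(acetyloxy)-1,4a-dimethyl-6-methylidene-5-[(2E)-3-methyl-4-oxobut-2-en-1-yl]decahydronaphthalene-1-carboxylate
Product: 27 methyl (1R,4S,4aS,5R,8aS)-4-(acetyloxy)-1,4a-dimethyl-6-methylidene-5-[(2E)-3-methylpenta-2,4-dien-1-yl]decahydronaphthalene-1-carboxylate (CNP0235031.1)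
Conditions: Ph3PCH3Br, KHMDS (KN(SiMe3)2), THF, 0 °C; then 26, −78 → 0 °C
Reagents that add atoms: methylidenetriphenylphosphorane (from methyltriphenylphosphonium bromide), C=P(c1ccccc1)(c1ccccc1)c1ccccc1
Why: Wittig methylenation of the enal carbonyl completes the (E)-1,3-diene without touching the C12=C13 geometry, the aldehyde reacting far faster than the acetate or the hindered ester at low temperature with a slight excess of ylide.

Compound list
1 | propane-1,3-diol | OCCCO | starting material
2 | 3-[(triisopropylsilyl)oxy]propan-1-ol | OCCCO[Si](C(C)C)(C(C)C)C(C)C | intermediate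
3 | 3-[(triisopropylsilyl)oxy]propanal | O=CCCO[Si](C(C)C)(C(C)C)C(C)C | intermediate
4 | triethyl phosphonoacetate | CCOC(=O)CP(=O)(OCC)OCC | starting material
5 | 4-bromobut-1-yne | BrCCC#C | starting material
6 | ethyl 2-(diethoxyphosphoryl)hex-5-ynoate (racemic) | CCOC(=O)C(CCC#C)P(=O)(OCC)OCC | intermediate
7 | ethyl (2E)-2-(but-3-yn-1-yl)-5-[(triisopropylsilyl)oxy]pent-2-enoate | CCOC(=O)/C(CCC#C)=C/CCO[Si](C(C)C)(C(C)C)C(C)C | intermediate
8 | (2E)-2-(but-3-yn-1-yl)-5-[(triisopropylsilyl)oxy]pent-2-en-1-ol | OC/C(CCC#C)=C/CCO[Si](C(C)C)(C(C)C)C(C)C | intermediate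
9 | propanoyl chloride | CCC(Cl)=O | starting material
10 | (2E)-2-(but-3-yn-1-yl)-5-[(triisopropylsilyl)oxy]pent-2-en-1-yl propanoate | CCC(=O)OC/C(CCC#C)=C/CCO[Si](C(C)C)(C(C)C)C(C)C | intermediate
11 | boron ketene acetal of 10: O-[(4S,5S)-1,3-bis{[3,5-bis(trifluoromethyl)phenyl]sulfonyl}-4,5-diphenyl-1,3,2-diazaborolidin-2-yl] ketene acetal, methyl cis to O–B | C/C=C(\OB1N(S(=O)(=O)c2cc(cc(c2)C(F)(F)F)C(F)(F)F)[C@@H](c2ccccc2)[C@H](c2ccccc2)N1S(=O)(=O)c1cc(cc(c1)C(F)(F)F)C(F)(F)F)OC/C(CCC#C)=C/CCO[Si](C(C)C)(C(C)C)C(C)C | intermediate (not isolated)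
12 | (2S,3S)-2-methyl-4-methylidene-3-{2-[(triisopropylsilyl)oxy]ethyl}oct-7-ynoic acid | OC(=O)[C@@H](C)[C@H](CCO[Si](C(C)C)(C(C)C)C(C)C)C(=C)CCC#C | intermediate
13 | (2S,3S)-N-methoxy-N,2-dimethyl-4-methylidene-3-{2-[(triisopropylsilyl)oxy]ethyl}oct-7-ynamide | CON(C)C(=O)[C@@H](C)[C@H](CCO[Si](C(C)C)(C(C)C)C(C)C)C(=C)CCC#C | intermediate
14 | (4S,5S)-4-methyl-6-methylidene-5-{2-[(triisopropylsilyl)oxy]ethyl}dec-1-en-9-yn-3-one | C=CC(=O)[C@@H](C)[C@H](CCO[Si](C(C)C)(C(C)C)C(C)C)C(=C)CCC#C | intermediate
15 | (3Z,5R)-3-[(tert-butyldimethylsilyl)oxy]-4-methyl-6-methylidene-5-{2-[(triisopropylsilyl)oxy]ethyl}deca-1,3-dien-9-yne | C=C/C(O[Si](C)(C)C(C)(C)C)=C(\C)[C@H](CCO[Si](C(C)C)(C(C)C)C(C)C)C(=C)CCC#C | intermediate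
16 | lithium acetylide of 15 | C=C/C(O[Si](C)(C)C(C)(C)C)=C(\C)[C@H](CCO[Si](C(C)C)(C(C)C)C(C)C)C(=C)CCC#C[Li] | intermediate (not isolated)
17 | methyl (7R,8Z)-9-[(tert-butyldimethylsilyl)oxy]-8-methyl-6-methylidene-7-{2-[(triisopropylsilyl)oxy]ethyl}undeca-8,10-dien-2-ynoate | C=C/C(O[Si](C)(C)C(C)(C)C)=C(\C)[C@H](CCO[Si](C(C)C)(C(C)C)C(C)C)C(=C)CCC#CC(=O)OC | intermediate (key-step precursor)
18 | methyl (4aS,5R)-4-[(tert-butyldimethylsilyl)oxy]-4a-methyl-6-methylidene-5-{2-[(triisopropylsilyl)oxy]ethyl}-2,4a,5,6,7,8-hexahydronaphthalene-1-carboxylate | CC(C)[Si](C(C)C)(C(C)C)OCC[C@@H]1C(=C)CCC2=C(C(=O)OC)CC=C(O[Si](C)(C)C(C)(C)C)[C@@]12C | intermediate (key-step product)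
19 | lithium ester enolate at C4 of the trans-fused reduction product of 18 (C5, C9, C10 as in 20) | CC(C)[Si](C(C)C)(C(C)C)OCC[C@@H]1C(=C)CC[C@H]2[C@@]1(C)C(O[Si](C)(C)C(C)(C)C)=CCC2=C(O[Li])OC | intermediate (not isolated)
20 | methyl (1R,4aS,5R,8aS)-4-[(tert-butyldimethylsilyl)oxy]-1,4a-dimethyl-6-methylidene-5-{2-[(triisopropylsilyl)oxy]ethyl}-1,2,4a,5,6,7,8,8a-octahydronaphthalene-1-carboxylate | CC(C)[Si](C(C)C)(C(C)C)OCC[C@@H]1C(=C)CC[C@H]2[C@@]1(C)C(O[Si](C)(C)C(C)(C)C)=CC[C@@]2(C)C(=O)OC | intermediate
21 | methyl (1R,4aS,5R,8aS)-1,4a-dimethyl-6-methylidene-4-oxo-5-{2-[(triisopropylsilyl)oxy]ethyl}decahydronaphthalene-1-carboxylate | CC(C)[Si](C(C)C)(C(C)C)OCC[C@@H]1C(=C)CC[C@H]2[C@@]1(C)C(=O)CC[C@@]2(C)C(=O)OC | intermediate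
22 | methyl (1R,4S,4aS,5R,8aS)-4-hydroxy-1,4a-dimethyl-6-methylidene-5-{2-[(triisopropylsilyl)oxy]ethyl}decahydronaphthalene-1-carboxylate | CC(C)[Si](C(C)C)(C(C)C)OCC[C@@H]1C(=C)CC[C@H]2[C@@]1(C)[C@@H](O)CC[C@@]2(C)C(=O)OC | intermediate
23 | methyl (1R,4S,4aS,5R,8aS)-4-(acetyloxy)-1,4a-dimethyl-6-methylidene-5-{2-[(triisopropylsilyl)oxy]ethyl}decahydronaphthalene-1-carboxylate | CC(C)[Si](C(C)C)(C(C)C)OCC[C@@H]1C(=C)CC[C@H]2[C@@]1(C)[C@@H](OC(C)=O)CC[C@@]2(C)C(=O)OC | intermediate
24 | methyl (1R,4S,4aS,5R,8aS)-4-(acetyloxy)-5-(2-hydroxyethyl)-1,4a-dimethyl-6-methylidenedecahydronaphthalene-1-carboxylate | OCC[C@@H]1C(=C)CC[C@H]2[C@@]1(C)[C@@H](OC(C)=O)CC[C@@]2(C)C(=O)OC | intermediate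
25 | methyl (1R,4S,4aS,5R,8aS)-4-(acetyloxy)-1,4a-dimethyl-6-methylidene-5-(2-oxoethyl)decahydronaphthalene-1-carboxylate | O=CC[C@@H]1C(=C)CC[C@H]2[C@@]1(C)[C@@H](OC(C)=O)CC[C@@]2(C)C(=O)OC | intermediate
26 | methyl (1R,4S,4aS,5R,8aS)-4-(acetyloxy)-1,4a-dimethyl-6-methylidene-5-[(2E)-3-methyl-4-oxobut-2-en-1-yl]decahydronaphthalene-1-carboxylate | O=C/C(C)=C/C[C@@H]1C(=C)CC[C@H]2[C@@]1(C)[C@@H](OC(C)=O)CC[C@@]2(C)C(=O)OC | intermediate
27 | methyl (1R,4S,4aS,5R,8aS)-4-(acetyloxy)-1,4a-dimethyl-6-methylidene-5-[(2E)-3-methylpenta-2,4-dien-1-yl]decahydronaphthalene-1-carboxylate | C=C/C(C)=C/C[C@@H]1C(=C)CC[C@H]2[C@@]1(C)[C@@H](OC(C)=O)CC[C@@]2(C)C(=O)OC | target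

Total step count: 20. Longest linear sequence: 19 steps (from 1 through steps 1, 2 and 4–20).

Steps most likely to fail

Step 12. The cycloaddition of the twisted, fully substituted diene terminus may be slow enough that a 1,5-hydrogen shift from the cis methyl or loss of the silyl enol ether on prolonged heating competes with ring closure. The fallback sets out from 17 and returns at 18, and makes the same two bonds stepwise by an anionic double Michael sequence. Anhydrous fluoride (n-Bu4N[Ph3SiF2], THF, −78 → 0 °C) should unmask the cross-conjugated C10 enolate of 17, which adds to C5 of the ynoate and closes ring B. The allenoate so formed then adds to C3 of the regenerated enone and closes ring A. Protonation should give the keto enoate methyl (4aS,5R)-4a-methyl-6-methylidene-4-oxo-5-{2-[(triisopropylsilyl)oxy]ethyl}-2,3,4,4a,5,6,7,8-octahydronaphthalene-1-carboxylate F1, with C10 again governed by allylic strain from C9. Soft enolisation of F1 (TBSOTf, Et3N, CH2Cl2, 0 °C), possible only toward C2, gives 18.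

Step 7. Enolisation of the hindered ester by the bromoborane may be incomplete, or face discrimination (including leakage through a boat transition state) may be insufficient, so that enantiopurity at C9 erodes. The fallback sets out from 10 and returns at 12, and replaces asymmetric induction by resolution. Ester 10 is rearranged without chiral control (LDA 2.2 equiv, THF–DMPU, −78 °C, TMSCl, then rt) through the (Z)-O-trimethylsilyl ketene acetal carrying a C-silylated alkyne F2 (not isolated). Methanolysis (K2CO3, MeOH) should then give the racemic (2S*,3S*) acid F3 with the same relative configuration as 12. F3 is coupled with (4S)-4-benzyl-1,3-oxazolidin-2-one (DCC, DMAP, CH2Cl2) and the two diastereomeric imides are separated by chromatography. The imide (4S)-4-benzyl-3-[(2S,3S)-2-methyl-4-methylidene-3-{2-[(triisopropylsilyl)oxy]ethyl}oct-7-ynoyl]-1,3-oxazolidin-2-one F4 is cleaved with LiOH/H2O2 (THF/H2O, 0 °C) to 12.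

Step 13. The enolate may be protonated by the ammonia medium instead of methylated, the ester may be over-reduced, or facial discrimination at C4 may be weak in liquid ammonia. The fallback sets out from 18 and returns at 20, and separates reduction from alkylation. Compound 18 is reduced (Li, NH3/THF, t-BuOH, −78 °C) and quenched with solid NH4Cl to give the trans-fused saturated ester F5, the 1-demethyl analogue of 20 (C5, C9 and C10 as in 20, mixture of epimers at the ester-bearing carbon). F5 is then deprotonated with LDA in THF–DMPU at −78 °C and the lithium enolate is methylated with MeI under aprotic conditions, where entry anti to the axial C10 methyl is the established course, to give 20.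

Further compounds
F1 | step 12 | methyl (4aS,5R)-4a-methyl-6-methylidene-4-oxo-5-{2-[(triisopropylsilyl)oxy]ethyl}-2,3,4,4a,5,6,7,8-octahydronaphthalene-1-carboxylate | CC(C)[Si](C(C)C)(C(C)C)OCC[C@@H]1C(=C)CCC2=C(C(=O)OC)CCC(=O)[C@@]12C
F2 | step 7 | (Z)-O-trimethylsilyl ketene acetal of 10 with C-trimethylsilylated alkyne | C/C=C(\O[Si](C)(C)C)OC/C(CCC#C[Si](C)(C)C)=C/CCO[Si](C(C)C)(C(C)C)C(C)C
F3 | step 7 | racemic (2S*,3S*)-2-methyl-4-methylidene-3-{2-[(triisopropylsilyl)oxy]ethyl}oct-7-ynoic acid (racemate, relative configuration as in 12) | OC(=O)C(C)C(CCO[Si](C(C)C)(C(C)C)C(C)C)C(=C)CCC#C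
F4 | step 7 | (4S)-4-benzyl-3-[(2S,3S)-2-methyl-4-methylidene-3-{2-[(triisopropylsilyl)oxy]ethyl}oct-7-ynoyl]-1,3-oxazolidin-2-one | O=C1OC[C@H](Cc2ccccc2)N1C(=O)[C@@H](C)[C@H](CCO[Si](C(C)C)(C(C)C)C(C)C)C(=C)CCC#C
F5 | step 13 | 1-demethyl analogue of 20: trans-fused methyl 4-[(tert-butyldimethylsilyl)oxy]-4a-methyl-6-methylidene-5-{2-[(triisopropylsilyl)oxy]ethyl}-1,2,4a,5,6,7,8,8a-octahydronaphthalene-1-carboxylate, epimers at the ester-bearing carbon | CC(C)[Si](C(C)C)(C(C)C)OCC[C@@H]1C(=C)CC[C@H]2[C@@]1(C)C(O[Si](C)(C)C(C)(C)C)=CCC2C(=O)OC
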